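## Retrosynthetic overview

Locants are those of longipinane: C1 ketone, C2=C3, cyclobutane C4–C5–C11–C10, C6 gem-dimethyl, C7 and C9 ester carbons.

1. Target ⇐ diester of a bicyclo[2.1.1]hexan-2-one ("2-norlongipinan-1-one") by one-carbon ring enlargement (C2 inserted between C1 and C3); the esters ⇐ anti-selective Evans–Tishchenko reduction of a C7-hydroxy C9-ketone, then acylation.
2. Seven-membered ring ⇐ C9–C10 bond: SmI2 ketyl–olefin closure of a C9 aldehyde onto a C10 (phenylsulfonyl)methylidene group; the sulfone is cleaved in the same pot and becomes the C10 methyl.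
3. Enabling feature: C5 and C10 are the two one-carbon bridges of the cyclobutane in the bicyclo[2.1.1]hexane. The C6–C9 chain on C5 and the exocyclic π bond on C10 stand syn-axial, about 2.2 Å apart, so the seven-ring closure behaves like a six-ring closure and only one face of C10 can be reached.
4. Bicyclo[2.1.1]hexan-5-one ⇐ intramolecular ketene–alkene [2+2] of an acyclic dec-5-enoic acid (reverse prenylation, Wittig, crotylboration); its C1–O and C3–Me centres steer the cycloaddition and are erased later.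
5. Ring order: cyclobutane plus five-membered ring (step 9), seven-membered ring (step 13), five- to six-membered ring enlargement (steps 18–20).

Key step: step 13

Remark: in names of bicyclic and tricyclic intermediates, "2-norlongipinane" is the longipinane skeleton without C2 (C1 bonded to C3); C4, C5, C10 and C11 always have the configuration of the target, and the C10 methyl is syn to the C1–C3 bridge.

Remark: where a chiral ligand or borane is named, the enantiomer meant is the one that delivers the configuration drawn in the SMILES; the facial senses assumed are the usual ones for these reagent classes.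

## Route

Step 1
Reactants: 1 3-[(tert-butyldimethylsilyl)oxy]propan-1-ol; 2 3-methylbuta-1,2-diene
Product: 3 (3R)-1-[(tert-butyldimethylsilyl)oxy]-4,4-dimethylhex-5-en-3-ol
Conditions: [Ir(cod)Cl]2 (cat.), SEGPHOS (cat., enantiomer giving 3R), 3-nitrobenzoic acid (cat.), Cs2CO3 (cat.), toluene, 60 °C
Reagents that add atoms: none
Why: Iridium-catalysed transfer-hydrogenative reverse prenylation from the alcohol oxidation level, in which the alcohol is dehydrogenated in situ, the allene is hydrometalated to a 1,1-dimethylallyl iridium species that adds through its substituted terminus, and the chiral bisphosphine on iridium sets the carbinol centre (later C7) by reagent control.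

Step 2
Reactants: 3 (3R)-1-[(tert-butyldimethylsilyl)oxy]-4,4-dimethylhex-5-en-3-ol
Product: 4 (3R)-1-[(tert-butyldimethylsilyl)oxy]-4,4-dimethyl-3-[(triisopropylsilyl)oxy]hex-5-ene
Conditions: TIPSOTf, 2,6-lutidine, CH2Cl2, 0 °C to rt
Reagents that add atoms: triisopropylsilyl trifluoromethanesulfonate, CC(C)[Si](C(C)C)(C(C)C)OS(=O)(=O)C(F)(F)F
Why: Silyl triflate silylation of a hindered secondary alcohol, the TIPS group being chosen because it should outlast the later removal of two TBS groups.

Step 3
Reactants: 4 (3R)-1-[(tert-butyldimethylsilyl)oxy]-4,4-dimethyl-3-[(triisopropylsilyl)oxy]hex-5-ene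
Product: 5 (3R)-5-[(tert-butyldimethylsilyl)oxy]-2,2-dimethyl-3-[(triisopropylsilyl)oxy]pentanal
Conditions: O3, CH2Cl2, −78 °C; then PPh3
Reagents that add atoms: ozone, [O-][O+]=O
Why: Ozonolysis with reductive work-up cleaves the only alkene to a non-enolisable neopentyl aldehyde, so the adjacent stereocentre is not at risk.

Step 4
Reactants: 5 (3R)-5-[(tert-butyldimethylsilyl)oxy]-2,2-dimethyl-3-[(triisopropylsilyl)oxy]pentanal
Product: 6 (2E,5R)-7-[(tert-butyldimethylsilyl)oxy]-4,4-dimethyl-5-[(triisopropylsilyl)oxy]hept-2-enal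
Conditions: Ph3P=CHCHO, toluene, 90 °C
Reagents that add atoms: (triphenylphosphoranylidene)acetaldehyde, O=CC=P(c1ccccc1)(c1ccccc1)c1ccccc1
Why: Wittig olefination with the stabilised formyl ylide should give the (E)-enal and cannot epimerise the α-quaternary aldehyde.

Step 5
Reactants: 6 (2E,5R)-7-[(tert-butyldimethylsilyl)oxy]-4,4-dimethyl-5-[(triisopropylsilyl)oxy]hept-2-enal
Product: 7 (3R,4S,5E,8R)-10-[(tert-butyldimethylsilyl)oxy]-3,7,7-trimethyl-8-[(triisopropylsilyl)oxy]deca-1,5-dien-4-ol
Conditions: (E)-crotyl-B(Ipc)2 [from (+)-Ipc2BOMe], THF/Et2O, −78 °C; then NaOH, H2O2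
Reagents that add atoms: (+)-(E)-crotyldiisopinocampheylborane, C/C=C/CB(C1CC2CC(C1C)C2(C)C)C1CC2CC(C1C)C2(C)C
Why: Reagent-controlled crotylboration through a closed chair transition state, in which the (E)-crotyl geometry gives the anti (3R,4S) pair and the isopinocampheyl groups set the absolute sense over the remote C8 centre; both new centres are sacrificial controllers for step 9.

Step 6
Reactants: 7 (3R,4S,5E,8R)-10-[(tert-butyldimethylsilyl)oxy]-3,7,7-trimethyl-8-[(triisopropylsilyl)oxy]deca-1,5-dien-4-ol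
Product: 8 (3R,4S,5E,8R)-4,10-bis[(tert-butyldimethylsilyl)oxy]-3,7,7-trimethyl-8-[(triisopropylsilyl)oxy]deca-1,5-diene
Conditions: TBSOTf, 2,6-lutidine, CH2Cl2, −78 °C to 0 °C
Reagents that add atoms: tert-butyldimethylsilyl trifluoromethanesulfonate, CC(C)(C)[Si](C)(C)OS(=O)(=O)C(F)(F)F
Why: Standard silylation protects the allylic carbinol so that it survives ketene generation.

Step 7
Reactants: 8 (3R,4S,5E,8R)-4,10-bis[(tert-butyldimethylsilyl)oxy]-3,7,7-trimethyl-8-[(triisopropylsilyl)oxy]deca-1,5-diene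
Product: 9 (3R,4R,5E,8R)-4,10-bis[(tert-butyldimethylsilyl)oxy]-3,7,7-trimethyl-8-[(triisopropylsilyl)oxy]dec-5-en-1-ol
Conditions: 9-BBN, THF, 0 °C to rt; then NaOH, H2O2
Reagents that add atoms: hydrogen peroxide, OO
Why: Hydroboration–oxidation with the bulky 9-BBN should be selective for the terminal vinyl group over the hindered internal (E)-alkene and gives the anti-Markovnikov primary alcohol without touching a stereocentre (the C4 descriptor changes only through the priority rules).

Step 8
Reactants: 9 (3R,4R,5E,8R)-4,10-bis[(tert-butyldimethylsilyl)oxy]-3,7,7-trimethyl-8-[(triisopropylsilyl)oxy]dec-5-en-1-ol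
Product: 10 (3R,4R,5E,8R)-4,10-bis[(tert-butyldimethylsilyl)oxy]-3,7,7-trimethyl-8-[(triisopropylsilyl)oxy]dec-5-enoic acid
Conditions: TEMPO (cat.), PhI(OAc)2, MeCN/H2O (pH 7 buffer), rt
Reagents that add atoms: water, O
Why: Nitroxyl-catalysed oxidation in wet medium takes the primary alcohol through the aldehyde hydrate to the acid under near-neutral conditions that the silyl ethers should tolerate.

Step 9
Reactants: 10 (3R,4R,5E,8R)-4,10-bis[(tert-butyldimethylsilyl)oxy]-3,7,7-trimethyl-8-[(triisopropylsilyl)oxy]dec-5-enoic acid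
Product: 13 2-[(tert-butyldimethylsilyl)oxy]-3-methyl-6-{(3R)-5-[(tert-butyldimethylsilyl)oxy]-2-methyl-3-[(triisopropylsilyl)oxy]pentan-2-yl}bicyclo[2.1.1]hexan-5-one (2-silyloxy and 3-methyl cis and syn to the C5 carbonyl bridge; C6 chain anti to the C2–C3 bridge), via acid chloride 11 (not isolated), via ketene 12 (not isolated)
Conditions: 1-chloro-N,N,2-trimethylprop-1-en-1-amine, CH2Cl2, 0 °C; then slow addition to Et3N, toluene, 110 °C (high dilution)
Reagents that add atoms: none
Why: Intramolecular ketene–alkene [2+2] cycloaddition in which the two-atom tether allows only the bridged mode, suprafacial addition to the (E)-alkene places the neopentyl chain anti to the two-carbon bridge, and the alkene face is the one that keeps the C3 methyl and the C1 silyloxy group on the convex side away from the incoming alkene carbon, which fixes C4, C5 and C11 relative to the pre-set C7 centre.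

Step 10
Reactants: 13 the bicyclo[2.1.1]hexan-5-one of step 9
Product: 14 the 5-[(phenylsulfonyl)methylidene] derivative of 13 (mixture of alkene isomers)
Conditions: (EtO)2P(O)CH2SO2Ph, NaH, THF, 0 °C to rt
Reagents that add atoms: diethyl [(phenylsulfonyl)methyl]phosphonate, CCOP(=O)(CS(=O)(=O)c1ccccc1)OCC
Why: Horner–Wadsworth–Emmons olefination of a strained, non-enolisable cyclobutanone installs the acceptor alkene whose exocyclic carbon will become the C10 methyl, and the alkene geometry is irrelevant.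

Step 11
Reactants: 14 the vinyl sulfone of step 10
Product: 15 6-{(3R)-5-hydroxy-2-methyl-3-[(triisopropylsilyl)oxy]pentan-2-yl}-3-methyl-5-[(phenylsulfonyl)methylidene]bicyclo[2.1.1]hexan-2-ol
Conditions: HF·pyridine, pyridine, THF, 0 °C to rt
Reagents that add atoms: none
Why: Buffered fluoride desilylation should remove the primary and the less hindered secondary TBS ether much faster than the neopentyl secondary TIPS ether.

Step 12
Reactants: 15 the diol of step 11
Product: 16 (3R)-4-{2-hydroxy-3-methyl-5-[(phenylsulfonyl)methylidene]bicyclo[2.1.1]hexan-6-yl}-4-methyl-3-[(triisopropylsilyl)oxy]pentanal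
Conditions: TEMPO (cat.), PhI(OAc)2, CH2Cl2, rt
Reagents that add atoms: none
Why: Oxoammonium oxidation under anhydrous conditions is selective for the primary alcohol over the hindered secondary one and stops at the aldehyde.

Step 13
Reactants: 16 the hydroxy aldehyde of step 12
Product: 18 7-[(triisopropylsilyl)oxy]-2-norlongipinane-1,9-diol (C9 epimers), via cyclised sulfone 17 (not isolated)
Conditions: SmI2 (excess), HMPA, t-BuOH, THF, −78 °C to rt
Reagents that add atoms: none
Why: SmI2 reduces the aldehyde to a ketyl radical anion that adds 7-exo-trig to the β-carbon (C10) of the cyclobutylidene sulfone, the α-sulfonyl radical is reduced and protonated to 17, and further SmI2/HMPA cleaves the C–S bond so that the sulfonylmethyl group becomes the C10 methyl. The closest known reaction type is the SmI2 ketyl–olefin reductive cyclisation of aldehydes onto vinyl sulfones or acrylates, established for five- to seven-membered rings and for quaternary centres, followed by the known SmI2/HMPA desulfonylation. One ring is closed, the seven-membered carbocycle, in the exo mode; because the bicyclo[2.1.1]hexane holds C5 and C10 syn-axial about 2.2 Å apart, the closure has the entropic cost of a six-ring closure and is further helped by the gem-dimethyl group and by relief of alkylidenecyclobutane strain. The new quaternary centre C10 is controlled by the tether, since the ketyl can reach only the face of C10 that carries the C5 chain, which puts the future methyl syn to the two-carbon bridge for both alkene isomers of 16; the C9 carbinol centre need not be controlled because step 14 oxidises it. The step needs reduction of the aldehyde in preference to every other group, which is secured because no other carbonyl is present and silyl ether and free hydroxyl are inert, and it needs cyclisation to outrun simple reduction or loss of the β-silyloxy group, which the pre-organisation, HMPA and a weak proton source (tert-butanol) should secure.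

Step 14
Reactants: 18 7-[(triisopropylsilyl)oxy]-2-norlongipinane-1,9-diol (C9 epimers)
Product: 19 (7R)-7-[(triisopropylsilyl)oxy]-2-norlongipinane-1,9-dione
Conditions: DMP, NaHCO3, CH2Cl2, rt
Reagents that add atoms: none
Why: Periodinane oxidation of both secondary alcohols makes the C1 ketone needed for the ring enlargement and at the same time converges both C9 epimers to one ketone.

Step 15
Reactants: 19 (7R)-7-[(triisopropylsilyl)oxy]-2-norlongipinane-1,9-dione
Product: 20 (7R)-7-hydroxy-2-norlongipinane-1,9-dione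
Conditions: HF·pyridine, THF, rt
Reagents that add atoms: none
Why: Acidic fluoride removes the hindered TIPS ether without the base-induced retro-aldol or elimination that a β-silyloxy ketone would risk with basic fluoride.

Step 16
Reactants: 20 (7R)-7-hydroxy-2-norlongipinane-1,9-dione
Product: 21 (7R,9R)-9-hydroxy-1-oxo-2-norlongipinan-7-yl 3-methylbut-2-enoate
Conditions: 3-methylbut-2-enal (excess), SmI2 (30 mol %, premixed with the aldehyde), THF, −10 °C
Reagents that add atoms: 3-methylbut-2-enal, CC(C)=CC=O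
Why: Evans–Tishchenko reduction, in which the hemiacetal formed at the C7 hydroxyl delivers its hydride to the C9 ketone within a six-membered chelate at trivalent samarium, sets C9 anti to C7 and leaves the C7 oxygen as the 3-methylbut-2-enoate, while the C1 ketone has no β-hydroxyl and is not reduced.

Step 17
Reactants: 21 (7R,9R)-9-hydroxy-1-oxo-2-norlongipinan-7-yl 3-methylbut-2-enoate
Product: 22 (7R,9R)-9-(3-methylbutanoyloxy)-1-oxo-2-norlongipinan-7-yl 3-methylbut-2-enoate
Conditions: 3-methylbutanoyl chloride, pyridine, DMAP (cat.), CH2Cl2, rt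
Reagents that add atoms: 3-methylbutanoyl chloride, CC(C)CC(Cl)=O
Why: DMAP-catalysed acylation of the only free hydroxyl gives the second ester without disturbing a stereocentre.

Step 18
Reactants: 22 (7R,9R)-9-(3-methylbutanoyloxy)-1-oxo-2-norlongipinan-7-yl 3-methylbut-2-enoate
Product: 23 trimethylsilyl enol ether of 22 (C1=C3 double bond)
Conditions: TMSOTf, Et3N, CH2Cl2, 0 °C
Reagents that add atoms: trimethylsilyl trifluoromethanesulfonate, C[Si](C)(C)OS(=O)(=O)C(F)(F)F
Why: Soft enolisation can occur only toward C3 because C11 is a bridgehead, and ketones are silylated far faster than esters, so a single silyl enol ether forms and the sacrificial C3 centre is erased.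

Step 19
Reactants: 23 trimethylsilyl enol ether of 22
Product: 24 siloxycyclopropane of 23 (CH2 added across C1=C3)
Conditions: Et2Zn, CH2I2, CH2Cl2, 0 °C to rt
Reagents that add atoms: diiodomethane, ICI
Why: Simmons–Smith cyclopropanation is selective for the electron-rich, strained silyl enol ether over the electron-poor enoate alkene, and the face of addition is irrelevant because both new centres are lost in step 20.

Step 20
Reactants: 24 siloxycyclopropane of 23
Product: 26 CNP0214473.1, (4R,5S,7R,9R,10R,11R)-9-(3-methylbutanoyloxy)-7-(3-methylbut-2-enoyloxy)longipin-2-en-1-one, via β-chloro ketone 25 (not isolated)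
Conditions: FeCl3, DMF, 0 °C; then NaOAc, MeOH, 60 °C
Reagents that add atoms: none
Why: Ito–Saegusa-type ring enlargement, in which FeCl3 oxidises the siloxycyclopropane to an alkoxy radical whose β-scission of the internal C1–C3 bond gives the ring-enlarged tertiary C3 radical and then the chloride, and acetate-induced loss of HCl can go only toward C2 (C4 is a bridgehead), giving the 3-methyl enone.

## Compound list

1 | 3-[(tert-butyldimethylsilyl)oxy]propan-1-ol | OCCCO[Si](C)(C)C(C)(C)C | starting material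
2 | 3-methylbuta-1,2-diene | CC(C)=C=C | starting material
3 | (3R)-1-[(tert-butyldimethylsilyl)oxy]-4,4-dimethylhex-5-en-3-ol | C=CC(C)(C)[C@H](O)CCO[Si](C)(C)C(C)(C)C | intermediate
4 | (3R)-1-[(tert-butyldimethylsilyl)oxy]-4,4-dimethyl-3-[(triisopropylsilyl)oxy]hex-5-ene | C=CC(C)(C)[C@H](O[Si](C(C)C)(C(C)C)C(C)C)CCO[Si](C)(C)C(C)(C)C | intermediate
5 | (3R)-5-[(tert-butyldimethylsilyl)oxy]-2,2-dimethyl-3-[(triisopropylsilyl)oxy]pentanal | O=CC(C)(C)[C@H](O[Si](C(C)C)(C(C)C)C(C)C)CCO[Si](C)(C)C(C)(C)C | intermediate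
6 | (2E,5R)-7-[(tert-butyldimethylsilyl)oxy]-4,4-dimethyl-5-[(triisopropylsilyl)oxy]hept-2-enal | O=C/C=C/C(C)(C)[C@H](O[Si](C(C)C)(C(C)C)C(C)C)CCO[Si](C)(C)C(C)(C)C | intermediate
7 | (3R,4S,5E,8R)-10-[(tert-butyldimethylsilyl)oxy]-3,7,7-trimethyl-8-[(triisopropylsilyl)oxy]deca-1,5-dien-4-ol | C=C[C@@H](C)[C@@H](O)/C=C/C(C)(C)[C@H](O[Si](C(C)C)(C(C)C)C(C)C)CCO[Si](C)(C)C(C)(C)C | intermediate
8 | (3R,4S,5E,8R)-4,10-bis[(tert-butyldimethylsilyl)oxy]-3,7,7-trimethyl-8-[(triisopropylsilyl)oxy]deca-1,5-diene | C=C[C@@H](C)[C@@H](O[Si](C)(C)C(C)(C)C)/C=C/C(C)(C)[C@H](O[Si](C(C)C)(C(C)C)C(C)C)CCO[Si](C)(C)C(C)(C)C | intermediate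
9 | (3R,4R,5E,8R)-4,10-bis[(tert-butyldimethylsilyl)oxy]-3,7,7-trimethyl-8-[(triisopropylsilyl)oxy]dec-5-en-1-ol | OCC[C@@H](C)[C@@H](O[Si](C)(C)C(C)(C)C)/C=C/C(C)(C)[C@H](O[Si](C(C)C)(C(C)C)C(C)C)CCO[Si](C)(C)C(C)(C)C | intermediate
10 | (3R,4R,5E,8R)-4,10-bis[(tert-butyldimethylsilyl)oxy]-3,7,7-trimethyl-8-[(triisopropylsilyl)oxy]dec-5-enoic acid | OC(=O)C[C@@H](C)[C@@H](O[Si](C)(C)C(C)(C)C)/C=C/C(C)(C)[C@H](O[Si](C(C)C)(C(C)C)C(C)C)CCO[Si](C)(C)C(C)(C)C | intermediate
11 | acid chloride of 10 | ClC(=O)C[C@@H](C)[C@@H](O[Si](C)(C)C(C)(C)C)/C=C/C(C)(C)[C@H](O[Si](C(C)C)(C(C)C)C(C)C)CCO[Si](C)(C)C(C)(C)C | intermediate (not isolated)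
12 | ketene derived from 11 | O=C=C[C@@H](C)[C@@H](O[Si](C)(C)C(C)(C)C)/C=C/C(C)(C)[C@H](O[Si](C(C)C)(C(C)C)C(C)C)CCO[Si](C)(C)C(C)(C)C | intermediate (not isolated)
13 | 2-[(tert-butyldimethylsilyl)oxy]-3-methyl-6-{(3R)-5-[(tert-butyldimethylsilyl)oxy]-2-methyl-3-[(triisopropylsilyl)oxy]pentan-2-yl}bicyclo[2.1.1]hexan-5-one; 2-silyloxy and 3-methyl cis, syn to the carbonyl bridge; C6 chain anti to the C2–C3 bridge | O=C1[C@H]2[C@@H](C)[C@@H](O[Si](C)(C)C(C)(C)C)[C@@H]1[C@H]2C(C)(C)[C@H](O[Si](C(C)C)(C(C)C)C(C)C)CCO[Si](C)(C)C(C)(C)C | intermediate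
14 | 5-[(phenylsulfonyl)methylidene] analogue of 13 (carbonyl replaced by C=CH–SO2Ph; both alkene isomers) | O=S(=O)(C=C1[C@H]2[C@@H](C)[C@@H](O[Si](C)(C)C(C)(C)C)[C@@H]1[C@H]2C(C)(C)[C@H](O[Si](C(C)C)(C(C)C)C(C)C)CCO[Si](C)(C)C(C)(C)C)c1ccccc1 | intermediate
15 | 6-{(3R)-5-hydroxy-2-methyl-3-[(triisopropylsilyl)oxy]pentan-2-yl}-3-methyl-5-[(phenylsulfonyl)methylidene]bicyclo[2.1.1]hexan-2-ol (ring configuration as in 13) | O=S(=O)(C=C1[C@H]2[C@@H](C)[C@@H](O)[C@@H]1[C@H]2C(C)(C)[C@H](O[Si](C(C)C)(C(C)C)C(C)C)CCO)c1ccccc1 | intermediate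
16 | (3R)-4-{2-hydroxy-3-methyl-5-[(phenylsulfonyl)methylidene]bicyclo[2.1.1]hexan-6-yl}-4-methyl-3-[(triisopropylsilyl)oxy]pentanal (ring configuration as in 13) | O=S(=O)(C=C1[C@H]2[C@@H](C)[C@@H](O)[C@@H]1[C@H]2C(C)(C)[C@H](O[Si](C(C)C)(C(C)C)C(C)C)CC=O)c1ccccc1 | intermediate
17 | 7-[(triisopropylsilyl)oxy]-2-norlongipinane-1,9-diol whose C10 methyl carries a phenylsulfonyl group (C9 epimers) | O=S(=O)(C[C@@]12[C@H]3[C@@H](C)[C@@H](O)[C@@H]1[C@H]3C(C)(C)[C@H](O[Si](C(C)C)(C(C)C)C(C)C)CC2O)c1ccccc1 | intermediate (not isolated)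
18 | 7-[(triisopropylsilyl)oxy]-2-norlongipinane-1,9-diol (7R; C9 epimers; C10 methyl syn to the C1–C3 bridge) | C[C@@]12[C@H]3[C@@H](C)[C@@H](O)[C@@H]1[C@H]3C(C)(C)[C@H](O[Si](C(C)C)(C(C)C)C(C)C)CC2O | intermediate
19 | (7R)-7-[(triisopropylsilyl)oxy]-2-norlongipinane-1,9-dione | C[C@@]12[C@H]3[C@@H](C)C(=O)[C@@H]1[C@H]3C(C)(C)[C@H](O[Si](C(C)C)(C(C)C)C(C)C)CC2=O | intermediate
20 | (7R)-7-hydroxy-2-norlongipinane-1,9-dione | C[C@@]12[C@H]3[C@@H](C)C(=O)[C@@H]1[C@H]3C(C)(C)[C@H](O)CC2=O | intermediate
21 | (7R,9R)-9-hydroxy-1-oxo-2-norlongipinan-7-yl 3-methylbut-2-enoate | C[C@@]12[C@H]3[C@@H](C)C(=O)[C@@H]1[C@H]3C(C)(C)[C@H](OC(=O)C=C(C)C)C[C@H]2O | intermediate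
22 | (7R,9R)-9-(3-methylbutanoyloxy)-1-oxo-2-norlongipinan-7-yl 3-methylbut-2-enoate | C[C@@]12[C@H]3[C@@H](C)C(=O)[C@@H]1[C@H]3C(C)(C)[C@H](OC(=O)C=C(C)C)C[C@H]2OC(=O)CC(C)C | intermediate
23 | trimethylsilyl enol ether of 22 (C1=C3) | C[C@@]12[C@H]3C(C)=C(O[Si](C)(C)C)[C@@H]1[C@H]3C(C)(C)[C@H](OC(=O)C=C(C)C)C[C@H]2OC(=O)CC(C)C | intermediate
24 | siloxycyclopropane of 23 (CH2 bridging C1 and C3; either face) | C[C@@]12[C@H]3C4(C)CC4(O[Si](C)(C)C)[C@@H]1[C@H]3C(C)(C)[C@H](OC(=O)C=C(C)C)C[C@H]2OC(=O)CC(C)C | intermediate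
25 | 3-chloro-9-(3-methylbutanoyloxy)-7-(3-methylbut-2-enoyloxy)longipinan-1-one | C[C@@]12[C@H]3C(C)(Cl)CC(=O)[C@@H]1[C@H]3C(C)(C)[C@H](OC(=O)C=C(C)C)C[C@H]2OC(=O)CC(C)C | intermediate (not isolated)
26 | CNP0214473.1, (4R,5S,7R,9R,10R,11R)-9-(3-methylbutanoyloxy)-7-(3-methylbut-2-enoyloxy)longipin-2-en-1-one | CC(C)=CC(=O)O[C@@H]1C[C@@H](OC(=O)CC(C)C)[C@@]2(C)[C@@H]3C(=O)C=C(C)[C@H]2[C@@H]3C1(C)C | target

## Step count and risks

Total step count: 20. Longest linear sequence: 20 steps (the route is fully linear from 1).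

Steps most likely to fail:

1. Step 9 (ketene [2+2]). The monosubstituted ketene may dimerise or be quenched before it adds across the hindered 1,2-disubstituted alkene, and discrimination between the two alkene faces by the tether may be incomplete. Fallback, from acid 10 back to ketone 13: acid 10 is coupled with pyrrolidine (EDC·HCl, HOBt, CH2Cl2) to the pyrrolidine amide F1. Tf2O and 2,6-di-tert-butyl-4-methylpyridine in 1,2-dichloroethane at 80 °C convert it into the keteniminium triflate F2, a much stronger electrophile than the ketene. This should add across the same alkene in the same bridged mode to give the cyclobutaniminium triflate F3, and aqueous NaHCO3 hydrolysis then gives 13.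

2. Step 13 (key step). The ketyl may be reduced to the alcohol, or lose the β-silyloxy group, before the seven-membered ring closes, and the desulfonylation may stall. Fallback, from ketone 13 back to diol 18, with the polarity of the bond formation reversed: Wittig methylenation (Ph3P=CH2, THF) gives the methylidene compound F4. HF·pyridine removes both TBS groups to give diol F5, and TEMPO/PhI(OAc)2 oxidises the primary alcohol to the hydroxy aldehyde F6. Fe(acac)3 and PhSiH3 in EtOH/ethylene glycol at 60 °C then transfer a hydrogen atom to the exocyclic CH2, and the tertiary C10 radical adds to the C9 aldehyde (alkene–carbonyl radical cyclisation started by hydrogen-atom transfer). This should give 18 with the methyl group already in place.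

3. Step 16 (Evans–Tishchenko with an enal). The enal may enter conjugate or aldol-type side reactions at trivalent samarium, or the unsaturated acyl group may migrate between the C7 and C9 oxygens. Fallback, from hydroxy ketone 20 back to diester 22: the same reduction is run with the saturated aldehyde 3-methyl-3-(phenylselanyl)butanal, a routine substrate class for this reaction, to give the selenide ester F7. Acylation with 3-methylbutanoyl chloride (pyridine, DMAP) gives the diester F8. H2O2 in CH2Cl2/pyridine at 0 °C oxidises selenium, and syn-elimination should form the conjugated 3-methylbut-2-enoate, which is 22.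

## Further compounds

F1 | step 9 | pyrrolidine amide of acid 10 | O=C(C[C@@H](C)[C@@H](O[Si](C)(C)C(C)(C)C)/C=C/C(C)(C)[C@H](O[Si](C(C)C)(C(C)C)C(C)C)CCO[Si](C)(C)C(C)(C)C)N1CCCC1
F2 | step 9 | keteniminium triflate from F1 | [O-]S(=O)(=O)C(F)(F)F.C(=C[C@@H](C)[C@@H](O[Si](C)(C)C(C)(C)C)/C=C/C(C)(C)[C@H](O[Si](C(C)C)(C(C)C)C(C)C)CCO[Si](C)(C)C(C)(C)C)=[N+]1CCCC1
F3 | step 9 | cyclobutaniminium triflate (pyrrolidinium analogue of 13) | [O-]S(=O)(=O)C(F)(F)F.C1CC[N+](C1)=C1[C@H]2[C@@H](C)[C@@H](O[Si](C)(C)C(C)(C)C)[C@@H]1[C@H]2C(C)(C)[C@H](O[Si](C(C)C)(C(C)C)C(C)C)CCO[Si](C)(C)C(C)(C)C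
F4 | step 13 | 5-methylidene analogue of 13 | C=C1[C@H]2[C@@H](C)[C@@H](O[Si](C)(C)C(C)(C)C)[C@@H]1[C@H]2C(C)(C)[C@H](O[Si](C(C)C)(C(C)C)C(C)C)CCO[Si](C)(C)C(C)(C)C
F5 | step 13 | 6-{(3R)-5-hydroxy-2-methyl-3-[(triisopropylsilyl)oxy]pentan-2-yl}-3-methyl-5-methylidenebicyclo[2.1.1]hexan-2-ol | C=C1[C@H]2[C@@H](C)[C@@H](O)[C@@H]1[C@H]2C(C)(C)[C@H](O[Si](C(C)C)(C(C)C)C(C)C)CCO
F6 | step 13 | (3R)-4-(2-hydroxy-3-methyl-5-methylidenebicyclo[2.1.1]hexan-6-yl)-4-methyl-3-[(triisopropylsilyl)oxy]pentanal | C=C1[C@H]2[C@@H](C)[C@@H](O)[C@@H]1[C@H]2C(C)(C)[C@H](O[Si](C(C)C)(C(C)C)C(C)C)CC=O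
F7 | step 16 | (7R,9R)-9-hydroxy-1-oxo-2-norlongipinan-7-yl 3-methyl-3-(phenylselanyl)butanoate | C[C@@]12[C@H]3[C@@H](C)C(=O)[C@@H]1[C@H]3C(C)(C)[C@H](OC(=O)CC(C)(C)[Se]c1ccccc1)C[C@H]2O
F8 | step 16 | (7R,9R)-9-(3-methylbutanoyloxy)-1-oxo-2-norlongipinan-7-yl 3-methyl-3-(phenylselanyl)butanoate | C[C@@]12[C@H]3[C@@H](C)C(=O)[C@@H]1[C@H]3C(C)(C)[C@H](OC(=O)CC(C)(C)[Se]c1ccccc1)C[C@H]2OC(=O)CC(C)C
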